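Our vessel is closed, stirred and held at constant volume. In it starting material has two ways out: free enzyme turns it into target, and target itself takes it up to give side product.

| flask | starting material | free enzyme | temperature | remark | time |
|---|---|---|---|---|---|
| Wednesday's | 0.055 M | 5 µM | 40 °C | run made earlier |  |
| teal | 0.20 M | 20 µM | 40 °C |  | 3.0 h |
| ochre | 0.050 M | 5.0 µM | 40 °C |  | 3.0 h |
| green | 0.030 M | 8.0 µM | 40 °C |  | 3.0 h |
| red | 0.012 M | 20 µM | 40 °C |  | 3.0 h |
| amber | 0.012 M | 5.0 µM | 60 °C |  | 3.0 h |
| grey | 0.050 M | 8.0 µM | 40 °C |  | 3.0 h |

- Wednesday's (time / min: target / %, side product / %): 5.00: 5, 1; 8.00: 6, 1; 15.0: 11, 0; 25.0: 15, 11; 40.0: 14, 20; 60.0: 16, 32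

(standard deviation of a reading: 2 percentage points)

- percent here means starting material units held: one side product counts as two
- the earlier runs were read with a standard deviation of 2 percentage points
- steps thought possible: free enzyme -> unfolded enzyme; 2 free enzyme -> spent catalyst; starting material + free enzyme -> target + free enzyme; starting material + target -> side product
- the earlier runs do not show what temperature does; that part of a forecast is a guess
- no earlier run changes the charge of free enzyme; that part of a forecast is a guess

- ranking by share of target in all that became target or side product, from high to low, at 3.0 h (teal / ochre / green / red / amber / grey)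
- the share of target in all that became target or side product of the flask you put first, at 3.0 h
- the share of target in all that became target or side product of the flask you put last, at 3.0 h

Both ways use starting material, so we expect target to climb until it is eaten as fast as it is made, a steady state into which the charge of starting material need not enter. Wednesday's run seems to show one: target reads 15%, 14% and 16% from 25.0 min on, while side product keeps rising.

Before reading that level off, we ask what it must rest on. The length of a run matters little once a flask stands at its level, for those readings differ by about their scatter. The scatter, 2 percentage points on 15%, moves the level in proportion, and with it every number below that is a plain multiple of the level. No earlier run changes the enzyme charge or the charge of starting material, so what each does cannot be read from the runs; we guess that the level is proportional to the enzyme charge and free of the charge of starting material. Temperature is a guess too, so we leave amber, at 60 °C, unplaced.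

The number is 8.25 mM at 5 µM: this is the ceiling, the target concentration at which target is eaten as fast as it is made. Scaled, it becomes 13.2 mM at 8.0 µM and 33.0 mM at 20 µM. Where the charge stands above the ceiling, we take ceiling over charge as the share: green 44.0%, grey 26.4%, ochre and teal both 16.5%. Red's charge stands below its ceiling, and a rough count, ceiling over ceiling plus charge, gives 73.3%.

The forecast gave red > green > grey > teal > ochre > amber, from 72% down to 10%, with the remark “The order of amber against ochre, and of teal against grey, is uncertain”.

The flasks give red > amber > green > grey > ochre > teal, from 84.4% in red down to 0.818% in teal.

    free enzyme → unfolded enzyme (k = 1.90 × 10⁻⁶ s⁻¹, Ea = 191 kJ mol⁻¹)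
    2 free enzyme → spent catalyst (k = 110 M⁻¹ s⁻¹, Ea = 39.0 kJ mol⁻¹)
    starting material + free enzyme → target + free enzyme, rate k3*[starting material]*[free enzyme]/(1 + ([starting material]/Km3) + ([starting material]/Ksi3)^2) (42.0 mM, 32.0 mM, k = 210 M⁻¹ s⁻¹, Ea = 45.0 kJ mol⁻¹)
    starting material + target → side product (k = 0.0100 M⁻¹ s⁻¹, Ea = 52.0 kJ mol⁻¹)
    (constants at 40 °C)

At 3.00 h green holds 13.7 mM of target against our 13.2 mM, and ochre 8.39 mM against 8.25 mM, but teal holds 0.287 mM, far under its 33.0 mM. Red's neighbour, charged with 0.048 M of starting material, keeps the 20 µM of free enzyme, so its ceiling is 33.0 mM and its charge stands above that, which gives a share of 68.8%. That neighbour ends with 61.3% as side product and 36.7% as target, which is 17.6 mM, below the ceiling.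

All runs are simulated for an exercise; noise was put on by code.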